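**Plan**

1. Labels: furan ring O1, C2 (ylidene carbon), C3, C4, C5 (CMe2); Cα is the exocyclic carbon that bears CHO; chain C2 (CO2H, alkenyl) and chain C3 (CH2CHO, Cα) are the two stereocentres.
2. Cuts: ring O1–C2 and ring C3=C4. Ring C2, Cα and CHO form a 2-formyl ketone held as an enol ether. In the precursor the formyl oxygen carries the C5 carbinol carbon instead, so ring C3 (an acetyl CH3 on C2) and ring C4 (an aldehyde on C5) sit in a seven-membered 2H-oxepin-5-one that is not in the target. Further cuts: Cα–C2 (enamine acylation), chain C2–C3 (Ireland–Claisen), and the 1,1-disubstituted alkene (diketene opening).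
3. Forward, chain: diketene opening gives the 3-methylene acid; cross-metathesis and CBS reduction give the (S)-allylic alcohol; esterification, Ireland–Claisen rearrangement, cross-metathesis with a vinylboronate and oxidation give the CH2CHO arm; acetylation gives the 2-formyl ketone.
4. Forward, rings: enol triflate, tethering of 2-hydroxy-2-methylpropanal on the formyl oxygen and aldol condensation close the oxepinone (ring C3=C4). Aqueous acid then cleaves the tether, closes O1–C2 as a five-membered hemiketal, dehydrates to the 2-ylidene-2,5-dihydrofuran and frees the aldehyde and the ketone.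
5. Stereochemistry: both chain stereocentres come from the chair Ireland–Claisen step, with 1,3-chirality transfer from the (S)-carbinol set by CBS reduction; the exocyclic (E)-alkene comes from thermodynamic control of the push–pull enol ether in the last step.

Key step: step 9

Remark: 19 is taken as the catalogue compound (supplied as its dimer 3,3,6,6-tetramethyl-1,4-dioxane-2,5-diol, which gives the monomeric alkoxide on deprotonation).
Remark: acids 11, 14, 17 and 18 carry an acetal five atoms from the carboxyl group; they are worked up at pH 4–5, kept cold and used without storage, so that no pseudo-ester (6-ethoxy lactone) forms.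

**Route**

Step 1
Reactants: 1 2-(3-chloropropyl)-2-methyl-1,3-dioxolane; 2 diketene (4-methylideneoxetan-2-one)
Product: 4 3-methylidene-6-(2-methyl-1,3-dioxolan-2-yl)hexanoic acid, via Grignard reagent 3 (not isolated)
Conditions: Mg, THF, 40 °C; then 2, NiCl2 (5 mol%), THF, −40 to 0 °C; aq. citric acid (pH 4)
Reagents that add atoms: none
Why: Nickel-catalysed cross-coupling of the alkyl Grignard reagent at the vinylic C–O bond of diketene (opening of the β-lactone) should give the carboxylate with the 1,1-disubstituted alkene already in its final β,γ-position; no stereocentre is formed.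

Step 2
Reactants: 5 4,4-diethoxybut-1-ene; 6 but-3-en-2-one
Product: 7 (3E)-6,6-diethoxyhex-3-en-2-one
Conditions: second-generation Grubbs catalyst RuCl2(=CHPh)(PCy3)(1,3-dimesitylimidazolidin-2-ylidene) (3 mol%), 6 (3 equiv), CH2Cl2, 40 °C
Reagents that add atoms: none
Why: Olefin cross-metathesis between an unhindered terminal alkene and an electron-poor vinyl ketone should favour the cross product and give the E-enone, with loss of ethene.

Step 3
Reactants: 7 (3E)-6,6-diethoxyhex-3-en-2-one
Product: 8 (2S,3E)-6,6-diethoxyhex-3-en-2-ol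
Conditions: (R)-2-methyl-CBS-oxazaborolidine (10 mol%), catecholborane, toluene, −78 °C
Reagents that add atoms: none
Why: Corey–Bakshi–Shibata reduction, in which the (R)-oxazaborolidine binds the ketone with the alkenyl group as the large substituent and delivers hydride to the face that gives the (S)-carbinol, 1,2-reduction being favoured with catecholborane at low temperature.

Step 4
Reactants: 4 3-methylidene-6-(2-methyl-1,3-dioxolan-2-yl)hexanoic acid; 8 (2S,3E)-6,6-diethoxyhex-3-en-2-ol
Product: 9 (2S,3E)-6,6-diethoxyhex-3-en-2-yl 3-methylidene-6-(2-methyl-1,3-dioxolan-2-yl)hexanoate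
Conditions: EDC·HCl, DMAP (5 mol%), CH2Cl2, 0 °C
Reagents that add atoms: none
Why: Steglich-type carbodiimide esterification at 0 °C with little DMAP should acylate the secondary allylic alcohol with retention at the carbinol carbon and without moving the β,γ-double bond into conjugation.

Step 5
Reactants: 9 (2S,3E)-6,6-diethoxyhex-3-en-2-yl 3-methylidene-6-(2-methyl-1,3-dioxolan-2-yl)hexanoate
Product: 11 (2R,3R,4E)-3-(2,2-diethoxyethyl)-2-[5-(2-methyl-1,3-dioxolan-2-yl)pent-1-en-2-yl]hex-4-enoic acid, via silyl ketene acetal 10 (not isolated)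
Conditions: LiN(iPr)2, Me3SiCl, THF–DMPU (4:1), −78 to 25 °C; aq. citric acid (pH 4)
Reagents that add atoms: none
Why: Ireland–Claisen rearrangement, in which deprotonation between the ester and the alkene in the dipolar medium should give the ketene acetal with the alkenyl group cis to OSiMe3, which rearranges through a chair with the carbinol methyl group and the acetal-bearing chain equatorial, so that the (S)-carbinol centre is transferred to both new stereocentres (2R,3R by the sequence rules in 11, the arrangement that is 2R,3S in 24) and to the E-propenyl group.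

Step 6
Reactants: 11 (2R,3R,4E)-3-(2,2-diethoxyethyl)-2-[5-(2-methyl-1,3-dioxolan-2-yl)pent-1-en-2-yl]hex-4-enoic acid; 12 4,4,5,5-tetramethyl-2-vinyl-1,3,2-dioxaborolane
Product: 14 (2R,3S)-3-(2,2-diethoxyethyl)-2-[5-(2-methyl-1,3-dioxolan-2-yl)pent-1-en-2-yl]-5-oxopentanoic acid, via alkenylboronate 13 (not isolated)
Conditions: second-generation Grubbs catalyst RuCl2(=CHPh)(PCy3)(1,3-dimesitylimidazolidin-2-ylidene) (5 mol%), 12 (3 equiv), CH2Cl2, 40 °C; then 30% H2O2, NaHCO3, THF–H2O, 0 °C
Reagents that add atoms: hydrogen peroxide, OO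
Why: Cross-metathesis of the E-propenyl group with the vinylboronate (propene is lost, the 1,1-disubstituted alkene stays inert) and oxidation of the C–B bond should give the enol and hence the CH2CHO arm, with neither stereocentre touched.

Step 7
Reactants: 14 (2R,3S)-3-(2,2-diethoxyethyl)-2-[5-(2-methyl-1,3-dioxolan-2-yl)pent-1-en-2-yl]-5-oxopentanoic acid
Product: 17 (2R,3S,4Z)-4-acetyl-3-(2,2-diethoxyethyl)-5-hydroxy-2-[5-(2-methyl-1,3-dioxolan-2-yl)pent-1-en-2-yl]pent-4-enoic acid, via enamine 15 (not isolated), via enaminone 16 (not isolated)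
Conditions: morpholine (1.1 equiv), Et3N, 4 Å molecular sieves, CH2Cl2, 20 °C; AcCl (2.2 equiv), 0 °C; then 1 M NaOH, THF, 0 °C; citric acid (pH 4)
Reagents that add atoms: acetyl chloride, CC(Cl)=O; water, O
Why: Stork enamine acylation, in which the aldehyde enamine is acylated at its β-carbon (the only enolizable carbon of this arm) to a vinylogous amide that cold hydroxide should hydrolyse to the 2-formyl ketone in its chelated hydroxymethylene form, the mixed anhydride formed at the carboxyl group being cleaved in the same work-up.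

Step 8
Reactants: 17 (2R,3S,4Z)-4-acetyl-3-(2,2-diethoxyethyl)-5-hydroxy-2-[5-(2-methyl-1,3-dioxolan-2-yl)pent-1-en-2-yl]pent-4-enoic acid
Product: 18 (2R,3S,4Z)-4-acetyl-3-(2,2-diethoxyethyl)-2-[5-(2-methyl-1,3-dioxolan-2-yl)pent-1-en-2-yl]-5-{[(trifluoromethyl)sulfonyl]oxy}pent-4-enoic acid
Conditions: PhNTf2 (1.1 equiv), Et3N (2.2 equiv), CH2Cl2, −20 °C
Reagents that add atoms: N-phenylbis(trifluoromethanesulfonimide), O=S(=O)(N(c1ccccc1)S(=O)(=O)C(F)(F)F)C(F)(F)F
Why: O-Sulfonylation of the chelated enolate of a 2-formyl ketone should take place at the less hindered hydroxymethylene oxygen and keep that oxygen cis to the acetyl group, and the triflimide reagent should react with the enolate much faster than with the carboxylate.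

Step 9
Reactants: 18 (2R,3S,4Z)-4-acetyl-3-(2,2-diethoxyethyl)-2-[5-(2-methyl-1,3-dioxolan-2-yl)pent-1-en-2-yl]-5-{[(trifluoromethyl)sulfonyl]oxy}pent-4-enoic acid; 19 2-hydroxy-2-methylpropanal
Product: 23 (2R,3S)-3-(2,2-diethoxyethyl)-3-(2,2-dimethyl-5-oxo-2,5-dihydrooxepin-6-yl)-2-[5-(2-methyl-1,3-dioxolan-2-yl)pent-1-en-2-yl]propanoic acid, via sodium alkoxide 20 (not isolated), via tethered aldehyde 21 (not isolated), via aldol 22 (not isolated)
Conditions: 19 (1.2 equiv), NaH (2.2 equiv), THF, 0 °C; 18, −78 to 0 °C; then lithium 2,2,6,6-tetramethylpiperidide (2.2 equiv), −78 to 0 °C; KH2PO4 buffer (pH 5)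
Reagents that add atoms: none
Why: The tertiary alkoxide 20 adds to the formyl-derived carbon of the β-triflyloxy enone 18 and expels triflate (vinylic substitution by addition–elimination), which hangs the aldehyde carbon (future ring C4) on the formyl oxygen; the hindered amide base then deprotonates the acetyl methyl group (future ring C3, the α' position of the vinylogous ester), and the enolate adds to the tethered aldehyde and loses hydroxide by E1cB, so that the C3=C4 bond forms inside a seven-membered 2H-oxepin-5-one. The closest known reaction types are the displacement of β-sulfonyloxy enones by alkoxides and the intramolecular aldol condensation of α'-enolates of β-alkoxy enones. The ring closes in the 7-(enolendo)-exo-trig mode, helped by the cis double bond of 21 (formyl oxygen and acetyl group on the same side) and by the gem-dimethyl group of the tether. The carbinol centre of aldol 22 is formed without control and is removed by the dehydration, the ring allows only a cis C3=C4 bond, and the two chain stereocentres are not touched because the acid is present as its carboxylate. The step needs the enolate to form at the methyl group and to attack only the tethered aldehyde: the other α-carbon of the ketone is the fully substituted enol-ether carbon, the tethered aldehyde has no α-hydrogen, the other aldehyde and ketone are masked as acetal and ketal, and any E isomer of 21 should be fed into the reacting Z isomer by reversible addition of the small excess of alkoxide 20 to the enol-ether carbon.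

Step 10
Reactants: 23 (2R,3S)-3-(2,2-diethoxyethyl)-3-(2,2-dimethyl-5-oxo-2,5-dihydrooxepin-6-yl)-2-[5-(2-methyl-1,3-dioxolan-2-yl)pent-1-en-2-yl]propanoic acid
Product: 24 (2R,3S)-3-[(1E)-1-(5,5-dimethylfuran-2(5H)-ylidene)-2-oxoethyl]-5-oxo-2-(6-oxohept-1-en-2-yl)pentanoic acid
Conditions: 1 M aq. HCl–THF (1:3), 0 to 20 °C
Reagents that add atoms: water, O
Why: Aqueous acid should hydrolyse the vinylogous ester at the formyl-derived carbon (freeing the CHO on Cα and the tertiary alcohol on a cis enone), the alcohol then closes the five-membered hemiketal on the ketone carbon (ring C2) and water is lost toward Cα to give the 2-ylidene-2,5-dihydrofuran, whose push–pull alkene can equilibrate to the E form (bulky chain next to the ring oxygen), while the diethyl acetal and the dioxolane are hydrolysed under the same conditions.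

**Compound list**

1 | 2-(3-chloropropyl)-2-methyl-1,3-dioxolane | CC1(CCCCl)OCCO1 | starting material
2 | diketene (4-methylideneoxetan-2-one) | C=C1CC(=O)O1 | starting material
3 | [3-(2-methyl-1,3-dioxolan-2-yl)propyl]magnesium chloride | CC1(CCC[Mg]Cl)OCCO1 | intermediate
4 | 3-methylidene-6-(2-methyl-1,3-dioxolan-2-yl)hexanoic acid | C=C(CCCC1(C)OCCO1)CC(=O)O | intermediate
5 | 4,4-diethoxybut-1-ene | C=CCC(OCC)OCC | starting material
6 | but-3-en-2-one | C=CC(C)=O | starting material
7 | (3E)-6,6-diethoxyhex-3-en-2-one | CC(=O)/C=C/CC(OCC)OCC | intermediate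
8 | (2S,3E)-6,6-diethoxyhex-3-en-2-ol | C[C@H](O)/C=C/CC(OCC)OCC | intermediate
9 | (2S,3E)-6,6-diethoxyhex-3-en-2-yl 3-methylidene-6-(2-methyl-1,3-dioxolan-2-yl)hexanoate | C=C(CCCC1(C)OCCO1)CC(=O)O[C@@H](C)/C=C/CC(OCC)OCC | intermediate
10 | {[(1Z)-1-{[(2S,3E)-6,6-diethoxyhex-3-en-2-yl]oxy}-3-methylidene-6-(2-methyl-1,3-dioxolan-2-yl)hex-1-en-1-yl]oxy}(trimethyl)silane | C=C(CCCC1(C)OCCO1)/C=C(\O[Si](C)(C)C)O[C@@H](C)/C=C/CC(OCC)OCC | intermediate
11 | (2R,3R,4E)-3-(2,2-diethoxyethyl)-2-[5-(2-methyl-1,3-dioxolan-2-yl)pent-1-en-2-yl]hex-4-enoic acid | C=C(CCCC1(C)OCCO1)[C@H](C(=O)O)[C@H](CC(OCC)OCC)/C=C/C | intermediate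
12 | 4,4,5,5-tetramethyl-2-vinyl-1,3,2-dioxaborolane | C=CB1OC(C)(C)C(C)(C)O1 | starting material
13 | (2R,3R,4E)-3-(2,2-diethoxyethyl)-2-[5-(2-methyl-1,3-dioxolan-2-yl)pent-1-en-2-yl]-5-(4,4,5,5-tetramethyl-1,3,2-dioxaborolan-2-yl)pent-4-enoic acid | C=C(CCCC1(C)OCCO1)[C@H](C(=O)O)[C@H](CC(OCC)OCC)/C=C/B1OC(C)(C)C(C)(C)O1 | intermediate
14 | (2R,3S)-3-(2,2-diethoxyethyl)-2-[5-(2-methyl-1,3-dioxolan-2-yl)pent-1-en-2-yl]-5-oxopentanoic acid | C=C(CCCC1(C)OCCO1)[C@H](C(=O)O)[C@H](CC(OCC)OCC)CC=O | intermediate
15 | (2R,3R,4E)-3-(2,2-diethoxyethyl)-2-[5-(2-methyl-1,3-dioxolan-2-yl)pent-1-en-2-yl]-5-(morpholin-4-yl)pent-4-enoic acid | C=C(CCCC1(C)OCCO1)[C@H](C(=O)O)[C@H](CC(OCC)OCC)/C=C/N1CCOCC1 | intermediate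
16 | (2R,3S,4E)-4-acetyl-3-(2,2-diethoxyethyl)-2-[5-(2-methyl-1,3-dioxolan-2-yl)pent-1-en-2-yl]-5-(morpholin-4-yl)pent-4-enoic acid | C=C(CCCC1(C)OCCO1)[C@H](C(=O)O)[C@H](CC(OCC)OCC)/C(C(C)=O)=C\N1CCOCC1 | intermediate
17 | (2R,3S,4Z)-4-acetyl-3-(2,2-diethoxyethyl)-5-hydroxy-2-[5-(2-methyl-1,3-dioxolan-2-yl)pent-1-en-2-yl]pent-4-enoic acid | C=C(CCCC1(C)OCCO1)[C@H](C(=O)O)[C@H](CC(OCC)OCC)/C(C(C)=O)=C/O | intermediate
18 | (2R,3S,4Z)-4-acetyl-3-(2,2-diethoxyethyl)-2-[5-(2-methyl-1,3-dioxolan-2-yl)pent-1-en-2-yl]-5-{[(trifluoromethyl)sulfonyl]oxy}pent-4-enoic acid | C=C(CCCC1(C)OCCO1)[C@H](C(=O)O)[C@H](CC(OCC)OCC)/C(C(C)=O)=C/OS(=O)(=O)C(F)(F)F | intermediate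
19 | 2-hydroxy-2-methylpropanal | CC(C)(O)C=O | starting material
20 | sodium 2-methyl-1-oxopropan-2-olate | CC(C)([O-])C=O.[Na+] | intermediate
21 | (2R,3S,4Z)-4-acetyl-3-(2,2-diethoxyethyl)-5-[(2-methyl-1-oxopropan-2-yl)oxy]-2-[5-(2-methyl-1,3-dioxolan-2-yl)pent-1-en-2-yl]pent-4-enoic acid | C=C(CCCC1(C)OCCO1)[C@H](C(=O)O)[C@H](CC(OCC)OCC)/C(C(C)=O)=C/OC(C)(C)C=O | intermediate
22 | (2R,3S)-3-(2,2-diethoxyethyl)-3-(3-hydroxy-2,2-dimethyl-5-oxo-2,3,4,5-tetrahydrooxepin-6-yl)-2-[5-(2-methyl-1,3-dioxolan-2-yl)pent-1-en-2-yl]propanoic acid (both carbinol epimers) | C=C(CCCC1(C)OCCO1)[C@H](C(=O)O)[C@H](CC(OCC)OCC)C2=COC(C)(C)C(O)CC2=O | intermediate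
23 | (2R,3S)-3-(2,2-diethoxyethyl)-3-(2,2-dimethyl-5-oxo-2,5-dihydrooxepin-6-yl)-2-[5-(2-methyl-1,3-dioxolan-2-yl)pent-1-en-2-yl]propanoic acid | C=C(CCCC1(C)OCCO1)[C@H](C(=O)O)[C@H](CC(OCC)OCC)C2=COC(C)(C)C=CC2=O | intermediate
24 | (2R,3S)-3-[(1E)-1-(5,5-dimethylfuran-2(5H)-ylidene)-2-oxoethyl]-5-oxo-2-(6-oxohept-1-en-2-yl)pentanoic acid | C=C(CCCC(C)=O)[C@H](C(=O)O)[C@H](CC=O)/C(C=O)=C1/C=CC(C)(C)O1 | target

**Step count and risks**

Total step count: 10. Longest linear sequence: 9 steps (steps 2 to 10, from 5 and 6); step 1 is a one-step branch to acid 4.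

Steps most likely to fail:

Step 9. The alkoxide of the α-hydroxy aldehyde may rearrange (α-ketol shift) or attack the sulfur of the triflate instead of the enol carbon, and the seven-membered aldol closure may lose to intermolecular aldol addition. The fallback sets out from 17 and comes back to the route at 24. 17 is converted into its trianion (NaH, 2 equiv, then LiN(iPr)2, 1.1 equiv, THF, 0 °C), in which the acetyl methyl group is the most nucleophilic carbon, as in the γ-reactions of 1,3-dicarbonyl dianions. Addition to alkoxide 20 at −78 °C should give the open-chain aldol (2R,3S,4Z)-3-(2,2-diethoxyethyl)-4-(3,4-dihydroxy-4-methylpentanoyl)-5-hydroxy-2-[5-(2-methyl-1,3-dioxolan-2-yl)pent-1-en-2-yl]pent-4-enoic acid F1, which needs no tether. Under the acid conditions of step 10 its tertiary hydroxyl closes the five-membered hemiketal on the ketone, and loss of two molecules of water and of the acetal and ketal groups gives 24.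

Step 10. Once the diethyl acetal is hydrolysed, the enol of the 2-formyl ketone may add to the freed aldehyde (2-hydroxydihydropyran, then 4H-pyran) faster than the hemiketal dehydrates, and the acid may shift the 1,1-disubstituted alkene into conjugation with the carboxyl group. The fallback sets out from 23 and comes back at 24. Morpholine (1.1 equiv, CH2Cl2, 0 °C) opens the vinylogous ester by amine exchange to the enaminone (2R,3S)-3-(2,2-diethoxyethyl)-4-[(2Z)-4-hydroxy-4-methylpent-2-enoyl]-2-[5-(2-methyl-1,3-dioxolan-2-yl)pent-1-en-2-yl]-5-(morpholin-4-yl)pent-4-enoic acid F2, whose freed tertiary alcohol closes on the ketone. In a pH 5 acetate buffer water is lost with the help of the enamine nitrogen and the iminium ion is hydrolysed, so that the dihydrofuran (2R,3S,4E)-3-(2,2-diethoxyethyl)-4-(5,5-dimethylfuran-2(5H)-ylidene)-2-[5-(2-methyl-1,3-dioxolan-2-yl)pent-1-en-2-yl]-5-oxopentanoic acid F3 forms while acetal and ketal stay in place. F3 is then unmasked under nearly neutral conditions with catalytic Ce(OTf)3 in wet nitromethane to give 24.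

Step 7. The enamine may be acylated at nitrogen instead of carbon, the aldehyde enamine may self-condense, chain C2 may epimerize through a ketene formed from the mixed anhydride, and the formyl group may be lost (retro-Claisen cleavage) during the hydroxide hydrolysis. The fallback sets out from 14 and comes back at 17. 14 is condensed with tert-butylamine (4 Å molecular sieves, CH2Cl2) to the imine (2R,3S)-5-(tert-butylimino)-3-(2,2-diethoxyethyl)-2-[5-(2-methyl-1,3-dioxolan-2-yl)pent-1-en-2-yl]pentanoic acid F4, obtained as its ammonium carboxylate. LiN(iPr)2 (3.2 equiv, THF, −78 °C) gives the aza-enolate of the carboxylate, which is acetylated at carbon with 1-acetylimidazole to the chelated enaminone (2R,3S,4Z)-4-acetyl-5-(tert-butylamino)-3-(2,2-diethoxyethyl)-2-[5-(2-methyl-1,3-dioxolan-2-yl)pent-1-en-2-yl]pent-4-enoic acid F5. F5 is hydrolysed in a two-phase mixture with aqueous oxalic acid at 0 °C to 17.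

**Further compounds**

F1 | step 9 | (2R,3S,4Z)-3-(2,2-diethoxyethyl)-4-(3,4-dihydroxy-4-methylpentanoyl)-5-hydroxy-2-[5-(2-methyl-1,3-dioxolan-2-yl)pent-1-en-2-yl]pent-4-enoic acid | C=C(CCCC1(C)OCCO1)[C@H](C(=O)O)[C@H](CC(OCC)OCC)/C(=C/O)C(=O)CC(O)C(C)(C)O
F2 | step 10 | (2R,3S)-3-(2,2-diethoxyethyl)-4-[(2Z)-4-hydroxy-4-methylpent-2-enoyl]-2-[5-(2-methyl-1,3-dioxolan-2-yl)pent-1-en-2-yl]-5-(morpholin-4-yl)pent-4-enoic acid | C=C(CCCC1(C)OCCO1)[C@H](C(=O)O)[C@H](CC(OCC)OCC)C(=CN1CCOCC1)C(=O)/C=C\C(C)(C)O
F3 | step 10 | (2R,3S,4E)-3-(2,2-diethoxyethyl)-4-(5,5-dimethylfuran-2(5H)-ylidene)-2-[5-(2-methyl-1,3-dioxolan-2-yl)pent-1-en-2-yl]-5-oxopentanoic acid | C=C(CCCC1(C)OCCO1)[C@H](C(=O)O)[C@H](CC(OCC)OCC)/C(C=O)=C2/C=CC(C)(C)O2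
F4 | step 7 | (2R,3S)-5-(tert-butylimino)-3-(2,2-diethoxyethyl)-2-[5-(2-methyl-1,3-dioxolan-2-yl)pent-1-en-2-yl]pentanoic acid | C=C(CCCC1(C)OCCO1)[C@H](C(=O)O)[C@H](CC(OCC)OCC)C/C=N/C(C)(C)C
F5 | step 7 | (2R,3S,4Z)-4-acetyl-5-(tert-butylamino)-3-(2,2-diethoxyethyl)-2-[5-(2-methyl-1,3-dioxolan-2-yl)pent-1-en-2-yl]pent-4-enoic acid | C=C(CCCC1(C)OCCO1)[C@H](C(=O)O)[C@H](CC(OCC)OCC)/C(C(C)=O)=C/NC(C)(C)C
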